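**Retrosynthetic overview**
1. Target ⇐ C18‑O‑silyl diene diol (late acetylation, then desilylation); the 2‑substituted butadiene ⇐ terminal alkyne + ethylene (enyne metathesis); alkyne and free C8 carbinol ⇐ a temporary δ‑lactone joining C13 to the C8 oxygen.
2. Key disconnection C4–C5 (ring A), made in the same operation as C9–C10 (ring B) and C8–O: epoxide‑initiated cation–olefin cascade of an acyclic (4Z,8E)‑epoxy‑diene tert‑butyl ester; ring order A → B → lactone.
3. Enabling feature: the secondary C3–O next to quaternary C4 (CH3, CH2O) is the imprint of a trisubstituted 2,3‑epoxy alcohol whose tertiary carbon becomes C4; the axial C9 chain (trans to the C10 methyl) beside an equatorial C8–O is the imprint of a (Z)‑olefin; the C8 oxygen lies δ to C13, within reach of a carboxyl terminator.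
4. Acyclic precursor ⇐ (2Z,6E)‑farnesol: two‑carbon extension with tert‑butyl acetate, terminal (E)‑allylic oxidation, Sharpless epoxidation with D‑(−)‑tartrate, silylation.

Key step: step 6

Remark: (2Z,6E)‑farnesol is taken as a purchasable single geometric isomer; ring and chain atoms are named by labdane numbering (C4 = quaternary carbon with CH3 and CH2OH, C5/C10 = ring‑fusion carbons, C8 = tertiary carbinol, C9 = carbon bearing the side chain C11–C16, C18 = the CH2O carbon on C4).

Step 1
Reactants: 1 (2Z,6E)-farnesol
Product: 2 (2Z,6E)-farnesyl bromide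
Conditions: PBr3 (0.4 equiv), Et2O, −10 °C
Reagents that add atoms: phosphorus tribromide, BrP(Br)Br
Why: Bromination of a primary allylic alcohol with PBr3 (SN2 on the phosphite ester) at low temperature should keep both olefin geometries, and no stereocentre is involved.

Step 2
Reactants: 2 (2Z,6E)-farnesyl bromide; 3 tert-butyl acetate
Product: 5 tert-butyl (4Z,8E)-5,9,13-trimethyltetradeca-4,8,12-trienoate, via lithium enolate of tert-butyl acetate 4 (not isolated)
Conditions: LDA, THF, −78 °C; then 2, DMPU, −78 → 0 °C
Reagents that add atoms: none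
Why: Ester enolate alkylation (SN2) of a primary allylic bromide, in which the tert-butyl group suppresses Claisen self-condensation and the new CH2–CH2 link leaves the Z-olefin untouched.

Step 3
Reactants: 5 tert-butyl (4Z,8E)-5,9,13-trimethyltetradeca-4,8,12-trienoate
Product: 6 tert-butyl (4Z,8E,12E)-14-hydroxy-5,9,13-trimethyltetradeca-4,8,12-trienoate
Conditions: SeO2 (0.2 equiv), t-BuOOH (70% aq.), salicylic acid (cat.), CH2Cl2, 0 °C → rt, stopped at partial conversion with recycling of 5
Reagents that add atoms: tert-butyl hydroperoxide, CC(C)(C)OO (oxygen relayed by catalytic selenium dioxide, O=[Se]=O)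
Why: Sharpless SeO2/t-BuOOH allylic oxidation (ene reaction, then [2,3]-sigmatropic shift) should prefer the (E)-methyl of the terminal isopropylidene unit over the internal olefins and give the (E)-allylic alcohol.

Step 4
Reactants: 6 tert-butyl (4Z,8E,12E)-14-hydroxy-5,9,13-trimethyltetradeca-4,8,12-trienoate
Product: 7 tert-butyl (4Z,8E)-11-[(2R,3R)-3-(hydroxymethyl)-3-methyloxiran-2-yl]-5,9-dimethylundeca-4,8-dienoate
Conditions: Ti(OiPr)4 (10 mol %), D-(−)-diethyl tartrate (12 mol %), t-BuOOH (anhydrous), 4 Å MS, CH2Cl2, −20 °C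
Reagents that add atoms: tert-butyl hydroperoxide, CC(C)(C)OO
Why: Katsuki–Sharpless asymmetric epoxidation acts only on the allylic-alcohol olefin, and D-(−)-tartrate should give the (2R,3R)-epoxy alcohol by reagent control, which fixes C3 and programmes C4.

Step 5
Reactants: 7 tert-butyl (4Z,8E)-11-[(2R,3R)-3-(hydroxymethyl)-3-methyloxiran-2-yl]-5,9-dimethylundeca-4,8-dienoate
Product: 8 tert-butyl (4Z,8E)-11-[(2R,3R)-3-{[tert-butyl(diphenyl)silyl]oxymethyl}-3-methyloxiran-2-yl]-5,9-dimethylundeca-4,8-dienoate
Conditions: TBDPSCl, imidazole, DMF, 0 °C → rt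
Reagents that add atoms: tert-butyl(chloro)diphenylsilane, CC(C)(C)[Si](Cl)(c1ccccc1)c1ccccc1
Why: Silylation of the primary alcohol gives a bulky, weakly Lewis-basic ether that should survive the Lewis acid of step 6 and keeps the future C18 oxygen apart from the C3 oxygen for the later acetylation.

Step 6
Reactants: 8 tert-butyl (4Z,8E)-11-[(2R,3R)-3-{[tert-butyl(diphenyl)silyl]oxymethyl}-3-methyloxiran-2-yl]-5,9-dimethylundeca-4,8-dienoate
Product: 10 (3R,4S,5S,8S,9R,10R)-18-(tert-butyldiphenylsilyloxy)-3-hydroxy-14,15,16-trinorlabdan-13,8-olide, via tert-butoxy oxocarbenium ion 9 (not isolated)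
Conditions: SnCl4 (2.0 equiv, Lewis-acid promoter), CH2Cl2 (5 mM), −78 → −60 °C; then sat. aq. NaHCO3
Reagents that add atoms: none
Why: SnCl4 activates the epoxide, which is opened at its tertiary carbon (future C4) in an SN2-like manner by the 8E-olefin; the resulting C10 cation is taken by the 4Z-olefin and the C8 cation by the ester carbonyl, after which oxocarbenium ion 9 loses isobutene to give the lactone. This is an epoxide-initiated cation–olefin polycyclisation in the Stork–Eschenmoser manifold, of the type that converts farnesylacetic acids into ambreinolide-type δ-lactones. Ring A closes 6-endo at the olefin (C4–C5 bond), ring B closes 6-endo (C9–C10 bond), and the six-membered lactone closes by carbonyl-oxygen capture at C8. C3 keeps the epoxide configuration and C4 is inverted, so both follow from the Sharpless epoxide and the E geometry of the allylic alcohol (CH2OSi equatorial, methyl axial); C5 and C10 become trans because the 8E-olefin adds anti through a chair; C9 carries its chain axial and trans to the C10 methyl because the olefin is 4Z; C8 takes its oxygen on the face of that chain because the tethered carbonyl can reach no other face, which leaves the C8 methyl axial. The step needs Markovnikov opening at the tertiary epoxide carbon despite the β-silyloxy group, chair–chair folding, and oxygen capture before proton loss; the tertiary centre and low temperature favour the first, the chair in which only the Z-imposed chain is axial favours the second, and the six-membered reach of the ester carbonyl favours the third.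

Step 7
Reactants: 10 (3R,4S,5S,8S,9R,10R)-18-(tert-butyldiphenylsilyloxy)-3-hydroxy-14,15,16-trinorlabdan-13,8-olide
Product: 12 (3R,4S,5S,8S,9R,10R)-18-(tert-butyldiphenylsilyloxy)-15,16-dinorlabd-13-yne-3,8-diol, via lactol 11 (not isolated)
Conditions: DIBAL-H (2.3 equiv), CH2Cl2, −78 °C; then MeOH, K2CO3, dimethyl (1-diazo-2-oxopropyl)phosphonate, 0 °C → rt
Reagents that add atoms: dimethyl (1-diazo-2-oxopropyl)phosphonate (Ohira–Bestmann reagent), COP(=O)(OC)C(=[N+]=[N-])C(C)=O
Why: Half-reduction of the δ-lactone to the lactol followed in the same flask by Seyferth–Gilbert homologation (Ohira–Bestmann modification) of its open hydroxy-aldehyde form should give the terminal alkyne and free the tertiary C8 carbinol without touching a stereocentre.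

Step 8
Reactants: 12 (3R,4S,5S,8S,9R,10R)-18-(tert-butyldiphenylsilyloxy)-15,16-dinorlabd-13-yne-3,8-diol; 13 ethylene
Product: 14 (3R,4S,5S,8S,9R,10R)-18-(tert-butyldiphenylsilyloxy)labda-13(16),14-diene-3,8-diol
Conditions: ethylene (1 atm), Grubbs second-generation catalyst (5 mol %), CH2Cl2, rt
Reagents that add atoms: none
Why: Ethylene–alkyne cross enyne metathesis turns a terminal alkyne into the 2-substituted 1,3-butadiene with full atom economy, and the substrate holds no other olefin that the ruthenium carbene could engage.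

Step 9
Reactants: 14 (3R,4S,5S,8S,9R,10R)-18-(tert-butyldiphenylsilyloxy)labda-13(16),14-diene-3,8-diol
Product: 15 (3R,4S,5S,8S,9R,10R)-3-acetoxy-18-(tert-butyldiphenylsilyloxy)labda-13(16),14-dien-8-ol
Conditions: Ac2O, pyridine, DMAP (cat.), CH2Cl2, 0 °C → rt
Reagents that add atoms: acetic anhydride, CC(=O)OC(C)=O
Why: DMAP-catalysed acylation should take the secondary C3 hydroxyl only, since the tertiary C8 hydroxyl is inert under these conditions and the primary oxygen is silylated.

Step 10
Reactants: 15 (3R,4S,5S,8S,9R,10R)-3-acetoxy-18-(tert-butyldiphenylsilyloxy)labda-13(16),14-dien-8-ol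
Product: 16 (3R,4S,5S,8S,9R,10R)-3-acetoxylabda-13(16),14-diene-8,18-diol (target)
Conditions: HF·pyridine, pyridine, THF, 0 °C → rt
Reagents that add atoms: none
Why: Fluoride-mediated cleavage of the silyl ether under buffered acidic conditions should free the primary alcohol without base-induced 1,3-acetyl migration and without harm to the diene or the tertiary alcohol.

**Compound list**
1 | (2Z,6E)-farnesol, (2Z,6E)-3,7,11-trimethyldodeca-2,6,10-trien-1-ol | OC/C=C(C)\CC/C=C(\C)CCC=C(C)C | starting material
2 | (2Z,6E)-farnesyl bromide, (2Z,6E)-1-bromo-3,7,11-trimethyldodeca-2,6,10-triene | BrC/C=C(C)\CC/C=C(\C)CCC=C(C)C | intermediate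
3 | tert-butyl acetate | CC(=O)OC(C)(C)C | starting material
4 | lithium enolate of tert-butyl acetate (lithium 1-tert-butoxyethenolate; not isolated) | [Li+].[O-]C(=C)OC(C)(C)C | intermediate
5 | tert-butyl (4Z,8E)-5,9,13-trimethyltetradeca-4,8,12-trienoate | CC(C)(C)OC(=O)CC/C=C(C)\CC/C=C(\C)CCC=C(C)C | intermediate
6 | tert-butyl (4Z,8E,12E)-14-hydroxy-5,9,13-trimethyltetradeca-4,8,12-trienoate | CC(C)(C)OC(=O)CC/C=C(C)\CC/C=C(\C)CC/C=C(\C)CO | intermediate
7 | tert-butyl (4Z,8E)-11-[(2R,3R)-3-(hydroxymethyl)-3-methyloxiran-2-yl]-5,9-dimethylundeca-4,8-dienoate | CC(C)(C)OC(=O)CC/C=C(C)\CC/C=C(\C)CC[C@H]1O[C@]1(C)CO | intermediate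
8 | tert-butyl (4Z,8E)-11-[(2R,3R)-3-{[tert-butyl(diphenyl)silyl]oxymethyl}-3-methyloxiran-2-yl]-5,9-dimethylundeca-4,8-dienoate | CC(C)(C)OC(=O)CC/C=C(C)\CC/C=C(\C)CC[C@H]1O[C@]1(C)CO[Si](c1ccccc1)(c1ccccc1)C(C)(C)C | intermediate
9 | tricyclic tert-butoxy oxocarbenium ion at C13 (C3 oxygen tin-bound, drawn as the alkoxide; ring stereocentres as in 10; not isolated) | CC(C)(C)O[C+]1CC[C@@H]2[C@]3(C)CC[C@@H]([O-])[C@](C)(CO[Si](c4ccccc4)(c4ccccc4)C(C)(C)C)[C@H]3CC[C@]2(C)O1 | intermediate
10 | (3R,4S,5S,8S,9R,10R)-18-(tert-butyldiphenylsilyloxy)-3-hydroxy-14,15,16-trinorlabdan-13,8-olide (trans-decalin, δ-lactone cis-fused through axial C11 and equatorial C8–O) | O=C1CC[C@@H]2[C@]3(C)CC[C@@H](O)[C@](C)(CO[Si](c4ccccc4)(c4ccccc4)C(C)(C)C)[C@H]3CC[C@]2(C)O1 | intermediate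
11 | lactol of 10 (C13 hemiacetal, both anomers; reacts through its open hydroxy-aldehyde form; not isolated) | OC1CC[C@@H]2[C@]3(C)CC[C@@H](O)[C@](C)(CO[Si](c4ccccc4)(c4ccccc4)C(C)(C)C)[C@H]3CC[C@]2(C)O1 | intermediate
12 | (3R,4S,5S,8S,9R,10R)-18-(tert-butyldiphenylsilyloxy)-15,16-dinorlabd-13-yne-3,8-diol | C#CCC[C@@H]1[C@]2(C)CC[C@@H](O)[C@](C)(CO[Si](c3ccccc3)(c3ccccc3)C(C)(C)C)[C@H]2CC[C@]1(C)O | intermediate
13 | ethylene | C=C | starting material
14 | (3R,4S,5S,8S,9R,10R)-18-(tert-butyldiphenylsilyloxy)labda-13(16),14-diene-3,8-diol | C=CC(=C)CC[C@@H]1[C@]2(C)CC[C@@H](O)[C@](C)(CO[Si](c3ccccc3)(c3ccccc3)C(C)(C)C)[C@H]2CC[C@]1(C)O | intermediate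
15 | (3R,4S,5S,8S,9R,10R)-3-acetoxy-18-(tert-butyldiphenylsilyloxy)labda-13(16),14-dien-8-ol | C=CC(=C)CC[C@@H]1[C@]2(C)CC[C@@H](OC(C)=O)[C@](C)(CO[Si](c3ccccc3)(c3ccccc3)C(C)(C)C)[C@H]2CC[C@]1(C)O | intermediate
16 | (3R,4S,5S,8S,9R,10R)-3-acetoxylabda-13(16),14-diene-8,18-diol | C=CC(=C)CC[C@@H]1[C@]2(C)CC[C@@H](OC(C)=O)[C@](C)(CO)[C@H]2CC[C@]1(C)O | target

**Step count:** 10 steps in total; longest linear sequence 10 steps (1 → 16).

**Steps most likely to fail**

Step 6. Ionisation at the tertiary epoxide carbon is slowed by the inductive pull of the neighbouring silyloxymethyl group, so hydride shift to a carbonyl compound or chloride capture may outrun olefin attack. The cascade may also stop by proton loss after one or two rings instead of lactone capture, and boat folding at the Z-olefin would erode control at C9. Fallback: starting from 8, the epoxide is opened by single-electron transfer with Cp2TiCl (from Cp2TiCl2 and Mn dust, THF, rt). The tertiary radical should then close both carbocycles 6-endo, with the olefin geometries translated as before, and end by β-hydride elimination to give the bicyclic 8(17)-olefin tert-butyl ester F1. In this radical manifold C4 would be set by the preference of the bulky silyloxymethyl group for the equatorial position, away from the C10 methyl. Treatment of F1 with TsOH in CH2Cl2 then cleaves the tert-butyl ester and closes the lactone by Markovnikov protonation of the exocyclic olefin and carboxyl capture on the face of the C9 chain, which returns to 10.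

Step 3. Site selection among three trisubstituted olefins may be poor, over-oxidation to the enal may occur, and conversion may be low. Fallback: starting from 5, the terminal olefin is functionalised selectively with NBS in aqueous THF to give the bromohydrin F2. K2CO3 in MeOH closes it to the terminal epoxide F3, and periodic acid cleaves this to the aldehyde F4. A Wittig reaction with 2-(triphenylphosphoranylidene)propanal gives the (E)-enal F5, and Luche reduction (NaBH4, CeCl3, MeOH) returns to 6 with the E geometry set by the stabilised ylide.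

Step 8. The ruthenium carbene may turn over slowly or be deactivated at the terminal alkyne, and the product diene may undergo secondary metathesis. Fallback: starting from lactone 10, addition of vinylmagnesium bromide (THF, −78 °C, cold acidic quench) should stop at the mono-adduct and give the δ-hydroxy vinyl ketone F6, in equilibrium with its hemiketal. Wittig methylenation with Ph3P=CH2 (excess, THF, 0 °C → rt) then builds the same 2-substituted diene and returns to 14, bypassing steps 7 and 8.

**Further compounds**
F1 | step 6 | tert-butyl 3-[bicyclic 8(17)-exo-methylene decalin]propanoate: 18-(tert-butyldiphenylsilyloxy)-3-hydroxy-14,15,16-trinorlabd-8(17)-en-13-oic acid tert-butyl ester, ring stereocentres C3, C4, C5, C9, C10 arranged as in 10 | CC(C)(C)OC(=O)CC[C@@H]1[C@]2(C)CC[C@@H](O)[C@](C)(CO[Si](c3ccccc3)(c3ccccc3)C(C)(C)C)[C@H]2CCC1=C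
F2 | step 3 | tert-butyl (4Z,8E)-12-bromo-13-hydroxy-5,9,13-trimethyltetradeca-4,8-dienoate (racemic) | CC(C)(C)OC(=O)CC/C=C(C)\CC/C=C(\C)CCC(Br)C(C)(C)O
F3 | step 3 | tert-butyl (4Z,8E)-11-(3,3-dimethyloxiran-2-yl)-5,9-dimethylundeca-4,8-dienoate (racemic) | CC(C)(C)OC(=O)CC/C=C(C)\CC/C=C(\C)CCC1OC1(C)C
F4 | step 3 | tert-butyl (4Z,8E)-5,9-dimethyl-12-oxododeca-4,8-dienoate | CC(C)(C)OC(=O)CC/C=C(C)\CC/C=C(\C)CCC=O
F5 | step 3 | tert-butyl (4Z,8E,12E)-5,9,13-trimethyl-14-oxotetradeca-4,8,12-trienoate | CC(C)(C)OC(=O)CC/C=C(C)\CC/C=C(\C)CC/C=C(\C)C=O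
F6 | step 8 | (3R,4S,5S,8S,9R,10R)-18-(tert-butyldiphenylsilyloxy)-3,8-dihydroxy-16-norlabd-14-en-13-one | C=CC(=O)CC[C@@H]1[C@]2(C)CC[C@@H](O)[C@](C)(CO[Si](c3ccccc3)(c3ccccc3)C(C)(C)C)[C@H]2CC[C@]1(C)O
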